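**Plan**
- Retrosynthetic cuts: the vanilloyl ester C6–O; the C8=C14 methylene (Peterson), the C6–O/C5–H pair (hydroboration) and the C9–O bond (enol silane oxidation); then C1–C5 and C1–C10 together (arene ring expansion); then C1–C2 (acylation of diazoethane) and C3–C4 (allylation of an aryl ketone).
- Enabling feature: the seven-membered ring C1/C5/C6/C7/C8/C9/C10 is an anisole ring (C5–C10, oxygen on C8, para to the ring-fusion carbon C5) with the methyl-bearing quaternary C1 inserted into its C5–C10 bond; C1 also belongs to the five-membered ring C1–C5.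
- Forward order: the acyclic chain is built first (C4 carbinol, C2 acid, α-methyl diazoketone); one rhodium carbenoid step then closes the cyclopentanone and expands the arene to the cycloheptatriene; the rest is functional-group work on the bicycle.
- Stereochemistry: C4 from a catalytic enantioselective allylboration; C1 from C4 in the carbenoid step; C9, C5 and C6 from reagent approach to the α-face, anti to the angular C1 methyl group.

Key step: step 6

Remark: daucane numbering is used (C1 quaternary ring-fusion carbon with its methyl, C2, C3, C4 carbinol carbon with isopropyl, C5 ring-fusion CH, C6–C10 round the seven-membered ring, C14 the carbon on C8). α is the face of H-5 and β the face of the C1 methyl group.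
Assumption: the antipode of the aminophenol catalyst of step 1 that gives the (R)-carbinol is used; the sense of induction is to be assigned by correlation in the first run.

Step 1
Reactants: 1 4'-methoxyisobutyrophenone; 2 allylboronic acid pinacol ester
Product: 3 (R)-3-(4-methoxyphenyl)-2-methylhex-5-en-3-ol
Conditions: 2 (1.5 equiv), 2-[(3-tert-butyl-2-hydroxybenzyl)amino]-N,N,3-trimethylbutanamide (3 mol%; enantiomer chosen for the (R)-carbinol), NaOtBu (5 mol%), MeOH (2 equiv), toluene, rt
Reagents that add atoms: none
Why: Catalytic enantioselective allylboration of a ketone, in which the chiral aminophenol-bound allylboron species should deliver the allyl group to one face of the aryl isopropyl ketone and so set C4 as the (R)-carbinol.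

Step 2
Reactants: 3 (R)-3-(4-methoxyphenyl)-2-methylhex-5-en-3-ol
Product: 4 (R)-triethyl{[3-(4-methoxyphenyl)-2-methylhex-5-en-3-yl]oxy}silane
Conditions: TESOTf, 2,6-lutidine, CH2Cl2, 0 °C → rt
Reagents that add atoms: triethylsilyl trifluoromethanesulfonate CC[Si](CC)(CC)OS(=O)(=O)C(F)(F)F
Why: Silyl triflate silylation of a hindered tertiary alcohol, with the lutidine buffer keeping the acid-labile p-methoxybenzylic carbinol from ionising.

Step 3
Reactants: 4 (R)-triethyl{[3-(4-methoxyphenyl)-2-methylhex-5-en-3-yl]oxy}silane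
Product: 6 (R)-3-(4-methoxyphenyl)-4-methyl-3-(triethylsilyloxy)pentanoic acid, via aldehyde 5 (not isolated)
Conditions: O3 (1 equiv), MeCN/H2O (9:1), 0 °C, N2 purge; then NaClO2, NaH2PO4, 2-methyl-2-butene, 0 °C → rt
Reagents that add atoms: ozone [O-][O+]=O; water O; sodium chlorite [Na+].[O-]Cl=O
Why: Telescoped ozonolysis–Pinnick oxidation, in which the terminal alkene should react with ozone far faster than the anisole ring, water converts the carbonyl oxide directly into the aldehyde, and buffered chlorite with a hypochlorite scavenger oxidises it to the acid without touching the silyl ether.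

Step 4
Reactants: 7 N-ethyl-N-nitrosourea
Product: 8 diazoethane (dried ethereal solution used at once)
Conditions: KOH (40% aq.), Et2O, −10 → 0 °C; ether layer decanted and dried over KOH pellets
Reagents that add atoms: none
Why: Base-induced decomposition of an N-alkyl-N-nitrosourea, the standard laboratory preparation of a diazoalkane.

Step 5
Reactants: 6 (R)-3-(4-methoxyphenyl)-4-methyl-3-(triethylsilyloxy)pentanoic acid; 8 diazoethane
Product: 10 (R)-2-diazo-5-(4-methoxyphenyl)-6-methyl-5-(triethylsilyloxy)heptan-3-one, via acid chloride 9 (not isolated)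
Conditions: 1-chloro-N,N,2-trimethylprop-1-en-1-amine, CH2Cl2, 0 °C → rt; then added to 8 (3 equiv), Et2O, −20 → 0 °C
Reagents that add atoms: none
Why: Acylation of a diazoalkane by an acid chloride (Arndt–Eistert-type diazoketone synthesis), with the acid chloride made under neutral conditions by the α-chloroenamine and excess diazoethane taking up the HCl so that the tertiary benzylic silyl ether never meets acid.

Step 6
Reactants: 10 (R)-2-diazo-5-(4-methoxyphenyl)-6-methyl-5-(triethylsilyloxy)heptan-3-one
Product: 12 (3R,8aR)-6-methoxy-8a-methyl-3-(propan-2-yl)-3-(triethylsilyloxy)-3,8a-dihydroazulen-1(2H)-one, via norcaradiene 11 (not isolated)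
Conditions: Rh2(OAc)4 (1 mol%), CH2Cl2, reflux, slow addition of 10
Reagents that add atoms: none
Why: Loss of N2 gives a rhodium carbenoid at C1 that adds across the C5–C10 (ipso–ortho) bond of the anisole ring, so that C1–C5 closes the cyclopentanone (five-membered closure onto the ipso carbon) and C1–C10 closes the cyclopropane of norcaradiene 11, whose disrotatory 6π-electrocyclic opening of the C5–C10 bond expands the benzene ring to the cycloheptatriene; this is the intramolecular Buchner reaction, well known for α-methyl α-diazoketones with a tethered arene. The new quaternary centre C1 is set relative to C4: in the envelope-like transition state the isopropyl group should sit pseudo-equatorial and the smaller silyloxy group pseudo-axial, so the carbenoid should engage the ortho carbon that places the C1 methyl cis to the silyloxy group and trans to the isopropyl group (8aR). The step needs arene addition to outrun 1,2-hydride shift from the carbenoid methyl group, C–H insertion into the isopropyl methine and attack on the ether oxygen; the electron-rich anisole ring, the fully substituted C4 in the tether and the hindered, weakly basic triethylsilyl ether should secure this. The para-methoxy group ends as the C8 enol ether, a masked C8 ketone.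

Step 7
Reactants: 12 (3R,8aR)-6-methoxy-8a-methyl-3-(propan-2-yl)-3-(triethylsilyloxy)-3,8a-dihydroazulen-1(2H)-one
Product: 14 (1R,3aR)-6-methoxy-3a-methyl-1-(propan-2-yl)-1-(triethylsilyloxy)-1,2,3,3a-tetrahydroazulene, via N-silylhydrazone 13 (not isolated)
Conditions: 1,2-bis(tert-butyldimethylsilyl)hydrazine, Sc(OTf)3 (cat.), CHCl3, rt → 55 °C, volatiles removed; then KOtBu, tBuOH, DMSO, rt → 60 °C
Reagents that add atoms: none
Why: Wolff–Kishner reduction in its N-silylhydrazone form, in which the hydrazone forms without free base (so the β-silyloxy ketone cannot eliminate) and then decomposes by an anionic path that should leave the enol ether, the triene (no ring C–H at C1 to shift) and the silyl ether intact and avoids the vinyl migrations a C2 radical would suffer.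

Step 8
Reactants: 14 (1R,3aR)-6-methoxy-3a-methyl-1-(propan-2-yl)-1-(triethylsilyloxy)-1,2,3,3a-tetrahydroazulene
Product: 15 4β-(triethylsilyloxy)-14-nordauca-5,9-dien-8-one
Conditions: oxalic acid (0.1 M aq.), THF, 0 °C → rt
Reagents that add atoms: water O
Why: Kinetic hydrolysis of a dienol ether, in which protonation at C7 and loss of methanol should give the β,γ-unsaturated ketone with the C5=C6 bond left in place (as in the oxalic acid hydrolysis of Birch-type dienol ethers), the weak general acid being chosen so that C-protonation outruns ionisation of the C4 silyloxy group.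

Step 9
Reactants: 15 4β-(triethylsilyloxy)-14-nordauca-5,9-dien-8-one
Product: 16 4β,8-bis(triethylsilyloxy)-14-nordauca-5,8-diene
Conditions: Et3SiH (1.5 equiv), RhCl(PPh3)3 (2 mol%), toluene, 60 °C
Reagents that add atoms: triethylsilane CC[SiH](CC)CC
Why: Rhodium-catalysed 1,4-hydrosilylation of the only enone with a monohydrosilane, which should put hydrogen on C10 and give the C8=C9 enol silane regiospecifically while the isolated, hindered C5=C6 bond stays untouched.

Step 10
Reactants: 16 4β,8-bis(triethylsilyloxy)-14-nordauca-5,8-diene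
Product: 18 4β,9α-bis(triethylsilyloxy)-14-nordauc-5-en-8-one, via silyloxy epoxide 17 (not isolated)
Conditions: mCPBA (1.05 equiv), NaHCO3, CH2Cl2, −40 → 0 °C
Reagents that add atoms: 3-chloroperoxybenzoic acid OOC(=O)c1cccc(Cl)c1
Why: Rubottom oxidation, in which the electron-rich enol silane should be epoxidised much faster than the hindered C5=C6 bond and from the α-face opposite the angular C1 methyl group, and 1,4-silyl migration in 17 then gives the 9α-silyloxy ketone (9S).

Step 11
Reactants: 18 4β,9α-bis(triethylsilyloxy)-14-nordauc-5-en-8-one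
Product: 19 4β,9α-bis(triethylsilyloxy)-14-(trimethylsilyl)dauc-5-en-8α-ol
Conditions: Me3SiCH2Li, CeCl3 (anhydrous), THF, −78 °C
Reagents that add atoms: (trimethylsilyl)methyllithium [Li]C[Si](C)(C)C
Why: Organocerium addition (first half of a Peterson methylenation), non-basic enough to add to the ketone without deprotonating the doubly activated C7; attack anti to the C9 silyloxy group should give the 8α-alcohol, and either C8 epimer serves the main route because this centre is lost in step 15.

Step 12
Reactants: 19 4β,9α-bis(triethylsilyloxy)-14-(trimethylsilyl)dauc-5-en-8α-ol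
Product: 20 4β,9α-bis(triethylsilyloxy)-14-(trimethylsilyl)-5αH-daucane-6α,8α-diol
Conditions: BH3·THF (excess), THF, 0 °C → rt; then NaOH (aq.), H2O2 (30%), 0 °C
Reagents that add atoms: hydrogen peroxide OO
Why: Hydroboration–oxidation of the only C=C bond left, with boron going to the less substituted C6 and hydrogen to C5 in a syn addition from the α-face, anti to the angular C1 methyl and the β-oriented C4 silyloxy and C8 CH2SiMe3 groups (as in the hydroboration of Δ5-steroids), which should set 5α-H (trans ring fusion, 5S) and 6α-OH (6S).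

Step 13
Reactants: 21 vanillic acid
Product: 23 4-(tert-butyldimethylsilyloxy)-3-methoxybenzoic acid, via bis-silyl derivative 22 (not isolated)
Conditions: TBSCl (2.5 equiv), imidazole, DMF, rt; then AcOH/THF/H2O, rt
Reagents that add atoms: tert-butyldimethylsilyl chloride CC(C)(C)[Si](C)(C)Cl
Why: Exhaustive silylation followed by selective hydrolysis of the far more labile silyl ester, which should leave the phenol masked as its silyl ether.

Step 14
Reactants: 20 4β,9α-bis(triethylsilyloxy)-14-(trimethylsilyl)-5αH-daucane-6α,8α-diol; 23 4-(tert-butyldimethylsilyloxy)-3-methoxybenzoic acid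
Product: 24 8α-hydroxy-4β,9α-bis(triethylsilyloxy)-14-(trimethylsilyl)-5αH-daucan-6α-yl 4-(tert-butyldimethylsilyloxy)-3-methoxybenzoate
Conditions: N-(3-dimethylaminopropyl)-N'-ethylcarbodiimide hydrochloride, DMAP, CH2Cl2, 0 °C → rt
Reagents that add atoms: none
Why: Steglich esterification, in which only the secondary C6 hydroxyl should be acylated because the C8 hydroxyl is tertiary and hindered.

Step 15
Reactants: 24 8α-hydroxy-4β,9α-bis(triethylsilyloxy)-14-(trimethylsilyl)-5αH-daucan-6α-yl 4-(tert-butyldimethylsilyloxy)-3-methoxybenzoate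
Product: 25 (3R,3aS,4S,7S,8aR)-3,7-dihydroxy-8a-methyl-6-methylidene-3-(propan-2-yl)decahydroazulen-4-yl 4-hydroxy-3-methoxybenzoate (4β,9α-dihydroxy-6α-vanilloyloxydauc-8(14)-ene)
Conditions: HF (48% aq.), MeCN, 0 °C → rt
Reagents that add atoms: none
Why: Acidic fluoride removes the three silyl ethers, and under the same conditions the β-hydroxysilane should undergo Peterson elimination (anti loss of water and the trimethylsilyl group through the β-silyl-stabilised C8 cation), which gives the exocyclic C8=C14 double bond regiospecifically.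

**Compound list**
1 | 4'-methoxyisobutyrophenone | CC(C)C(=O)c1ccc(OC)cc1 | starting material
2 | allylboronic acid pinacol ester | C=CCB1OC(C)(C)C(C)(C)O1 | starting material
3 | (R)-3-(4-methoxyphenyl)-2-methylhex-5-en-3-ol | CC(C)[C@](O)(CC=C)c1ccc(OC)cc1 | intermediate
4 | (R)-triethyl{[3-(4-methoxyphenyl)-2-methylhex-5-en-3-yl]oxy}silane | CC(C)[C@](O[Si](CC)(CC)CC)(CC=C)c1ccc(OC)cc1 | intermediate
5 | (R)-3-(4-methoxyphenyl)-4-methyl-3-(triethylsilyloxy)pentanal | CC(C)[C@](O[Si](CC)(CC)CC)(CC=O)c1ccc(OC)cc1 | intermediate (not isolated)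
6 | (R)-3-(4-methoxyphenyl)-4-methyl-3-(triethylsilyloxy)pentanoic acid | CC(C)[C@](O[Si](CC)(CC)CC)(CC(=O)O)c1ccc(OC)cc1 | intermediate
7 | N-ethyl-N-nitrosourea | CCN(N=O)C(N)=O | starting material
8 | diazoethane | CC=[N+]=[N-] | intermediate
9 | (R)-3-(4-methoxyphenyl)-4-methyl-3-(triethylsilyloxy)pentanoyl chloride | CC(C)[C@](O[Si](CC)(CC)CC)(CC(=O)Cl)c1ccc(OC)cc1 | intermediate (not isolated)
10 | (R)-2-diazo-5-(4-methoxyphenyl)-6-methyl-5-(triethylsilyloxy)heptan-3-one | CC(C)[C@](O[Si](CC)(CC)CC)(CC(=O)C(C)=[N+]=[N-])c1ccc(OC)cc1 | intermediate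
11 | norcaradiene valence tautomer of 12 (cyclopropane C1–C5–C10, diene C6=C7 and C8=C9) | CC(C)[C@]1(O[Si](CC)(CC)CC)CC(=O)[C@]2(C)[C@H]3C=C(OC)C=C[C@@]123 | intermediate (not isolated)
12 | (3R,8aR)-6-methoxy-8a-methyl-3-(propan-2-yl)-3-(triethylsilyloxy)-3,8a-dihydroazulen-1(2H)-one | CC(C)[C@]1(O[Si](CC)(CC)CC)CC(=O)[C@]2(C)C=CC(OC)=CC=C12 | intermediate
13 | N-(tert-butyldimethylsilyl)hydrazone of 12 | CC(C)[C@]1(O[Si](CC)(CC)CC)CC(=NN[Si](C)(C)C(C)(C)C)[C@]2(C)C=CC(OC)=CC=C12 | intermediate (not isolated)
14 | (1R,3aR)-6-methoxy-3a-methyl-1-(propan-2-yl)-1-(triethylsilyloxy)-1,2,3,3a-tetrahydroazulene | CC(C)[C@]1(O[Si](CC)(CC)CC)CC[C@]2(C)C=CC(OC)=CC=C12 | intermediate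
15 | 4β-(triethylsilyloxy)-14-nordauca-5,9-dien-8-one; (1R,3aR)-3a-methyl-1-(propan-2-yl)-1-(triethylsilyloxy)-2,3,3a,7-tetrahydroazulen-6(1H)-one | O=C1CC=C2[C@](C)(CC[C@@]2(O[Si](CC)(CC)CC)C(C)C)C=C1 | intermediate
16 | 4β,8-bis(triethylsilyloxy)-14-nordauca-5,8-diene | CC[Si](CC)(CC)OC1=CC[C@@]2(C)CC[C@@](O[Si](CC)(CC)CC)(C(C)C)C2=CC1 | intermediate
17 | 8α,9α-epoxy-4β,8β-bis(triethylsilyloxy)-14-nordauc-5-ene | CC[Si](CC)(CC)O[C@@]13CC=C2[C@](C)(CC[C@@]2(O[Si](CC)(CC)CC)C(C)C)C[C@@H]1O3 | intermediate (not isolated)
18 | 4β,9α-bis(triethylsilyloxy)-14-nordauc-5-en-8-one | O=C1CC=C2[C@](C)(CC[C@@]2(O[Si](CC)(CC)CC)C(C)C)C[C@@H]1O[Si](CC)(CC)CC | intermediate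
19 | 4β,9α-bis(triethylsilyloxy)-14-(trimethylsilyl)dauc-5-en-8α-ol | C[Si](C)(C)C[C@@]1(O)CC=C2[C@](C)(CC[C@@]2(O[Si](CC)(CC)CC)C(C)C)C[C@@H]1O[Si](CC)(CC)CC | intermediate
20 | 4β,9α-bis(triethylsilyloxy)-14-(trimethylsilyl)-5αH-daucane-6α,8α-diol | C[Si](C)(C)C[C@@]1(O)C[C@H](O)[C@@H]2[C@](C)(CC[C@@]2(O[Si](CC)(CC)CC)C(C)C)C[C@@H]1O[Si](CC)(CC)CC | intermediate
21 | vanillic acid (4-hydroxy-3-methoxybenzoic acid) | COc1cc(C(=O)O)ccc1O | starting material
22 | tert-butyldimethylsilyl 4-(tert-butyldimethylsilyloxy)-3-methoxybenzoate | COc1cc(C(=O)O[Si](C)(C)C(C)(C)C)ccc1O[Si](C)(C)C(C)(C)C | intermediate (not isolated)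
23 | 4-(tert-butyldimethylsilyloxy)-3-methoxybenzoic acid | COc1cc(C(=O)O)ccc1O[Si](C)(C)C(C)(C)C | intermediate
24 | 8α-hydroxy-4β,9α-bis(triethylsilyloxy)-14-(trimethylsilyl)-5αH-daucan-6α-yl 4-(tert-butyldimethylsilyloxy)-3-methoxybenzoate | C[Si](C)(C)C[C@@]1(O)C[C@H](OC(=O)c3ccc(O[Si](C)(C)C(C)(C)C)c(OC)c3)[C@@H]2[C@](C)(CC[C@@]2(O[Si](CC)(CC)CC)C(C)C)C[C@@H]1O[Si](CC)(CC)CC | intermediate
25 | (3R,3aS,4S,7S,8aR)-3,7-dihydroxy-8a-methyl-6-methylidene-3-(propan-2-yl)decahydroazulen-4-yl 4-hydroxy-3-methoxybenzoate | C=C1C[C@H](OC(=O)c2ccc(O)c(OC)c2)[C@@H]2[C@](C)(CC[C@@]2(O)C(C)C)C[C@@H]1O | target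

**Step count**
Total: 15 steps. Longest linear sequence: 13 steps (1, 2, 3, 5, 6, 7, 8, 9, 10, 11, 12, 14, 15); steps 4 and 13 are side branches.

**Steps most likely to fail**

Step 6 (carbenoid ring expansion). Before the carbenoid reaches the arene, hydride may migrate from its methyl group (giving a vinyl ketone) or the neighbouring silyl ether oxygen may attack it, and the two ortho carbons may be discriminated incompletely. The fallback separates ring expansion from methylation. It sets out from acid 6, which is converted into acid chloride 9 as in step 5. (Trimethylsilyl)diazomethane in MeCN/THF at 0 °C should then give the terminal diazoketone (R)-1-diazo-4-(4-methoxyphenyl)-5-methyl-4-(triethylsilyloxy)hexan-2-one F1, which has no hydrogen next to the carbene carbon and belongs to the most dependable class for intramolecular arene addition. Rh2(OAc)4 in refluxing CH2Cl2 should convert it into the 8a-unsubstituted azulenone (3R)-6-methoxy-3-(propan-2-yl)-3-(triethylsilyloxy)-3,8a-dihydroazulen-1(2H)-one F2, whose C8a epimers are of no consequence. LiHMDS in THF at −78 °C should remove the doubly allylic proton at C1, and methyl iodide should alkylate the enolate at C1 on the face anti to the isopropyl group. This gives 12, where the route is rejoined.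

Step 12 (hydroboration). Borane may approach the crowded C5=C6 bond from the β-face, giving the cis-fused 5β,6β-isomer, or add too slowly. The fallback delivers silicon and hydrogen intramolecularly from the 8α-hydroxyl and therefore relies on the 8α-epimer of 19 drawn in the list. It sets out from 19: chlorodimethylsilane, Et3N and DMAP in CH2Cl2 should give the hydridosilyl ether 8α-(dimethylsilyloxy)-4β,9α-bis(triethylsilyloxy)-14-(trimethylsilyl)dauc-5-ene F3. Pt2[(CH2=CHSiMe2)2O]3 (zerovalent platinum, catalytic) in toluene should then effect 5-exo intramolecular hydrosilylation, with silicon going to C6 and hydrogen to C5, both from the α-face fixed by the tether, to give the oxasilolane 6α,8α-(dimethylsilanediyloxy)-4β,9α-bis(triethylsilyloxy)-14-(trimethylsilyl)-5αH-daucane F4. Tamao oxidation (H2O2, KF, KHCO3, THF/MeOH) replaces the C6–Si bond by C6–OH with retention and frees the C8 hydroxyl, which gives 20, where the route is rejoined.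

Step 1 (allylboration). The catalyst may not distinguish the aryl and isopropyl faces of the ketone well enough, so that the carbinol forms with low enantiomeric purity. The fallback replaces catalytic asymmetric induction by a classical resolution. It sets out from ketone 1: a Reformatsky reaction (activated Zn, ethyl bromoacetate, THF, reflux) should give racemic ethyl 3-hydroxy-3-(4-methoxyphenyl)-4-methylpentanoate F5, and LiOH in THF/H2O the racemic 3-hydroxy-3-(4-methoxyphenyl)-4-methylpentanoic acid F6. Crystallisation with 1-phenylethylamine of the appropriate handedness should give the salt 1-phenylethylammonium (R)-3-hydroxy-3-(4-methoxyphenyl)-4-methylpentanoate F7. Aqueous citric acid frees (R)-3-hydroxy-3-(4-methoxyphenyl)-4-methylpentanoic acid F8. TESOTf (2.2 equiv) and 2,6-lutidine give triethylsilyl (R)-3-(4-methoxyphenyl)-4-methyl-3-(triethylsilyloxy)pentanoate F9, and AcOH/THF/H2O cleaves only the silyl ester to give 6, where the route is rejoined.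

**Further compounds**
F1 | step 6 | (R)-1-diazo-4-(4-methoxyphenyl)-5-methyl-4-(triethylsilyloxy)hexan-2-one | CC(C)[C@](O[Si](CC)(CC)CC)(CC(=O)C=[N+]=[N-])c1ccc(OC)cc1
F2 | step 6 | (3R)-6-methoxy-3-(propan-2-yl)-3-(triethylsilyloxy)-3,8a-dihydroazulen-1(2H)-one (C8a epimers) | CC(C)[C@]1(O[Si](CC)(CC)CC)CC(=O)C2C=CC(OC)=CC=C12
F3 | step 12 | 8α-(dimethylsilyloxy)-4β,9α-bis(triethylsilyloxy)-14-(trimethylsilyl)dauc-5-ene | C[Si](C)(C)C[C@@]1(O[SiH](C)C)CC=C2[C@](C)(CC[C@@]2(O[Si](CC)(CC)CC)C(C)C)C[C@@H]1O[Si](CC)(CC)CC
F4 | step 12 | 6α,8α-(dimethylsilanediyloxy)-4β,9α-bis(triethylsilyloxy)-14-(trimethylsilyl)-5αH-daucane (oxasilolane with Si on C6 and O on C8) | C[Si](C)(C)C[C@@]13C[C@H]([Si](C)(C)O3)[C@@H]2[C@](C)(CC[C@@]2(O[Si](CC)(CC)CC)C(C)C)C[C@@H]1O[Si](CC)(CC)CC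
F5 | step 1 | racemic ethyl 3-hydroxy-3-(4-methoxyphenyl)-4-methylpentanoate | CCOC(=O)CC(O)(C(C)C)c1ccc(OC)cc1
F6 | step 1 | racemic 3-hydroxy-3-(4-methoxyphenyl)-4-methylpentanoic acid | OC(=O)CC(O)(C(C)C)c1ccc(OC)cc1
F7 | step 1 | 1-phenylethylammonium (R)-3-hydroxy-3-(4-methoxyphenyl)-4-methylpentanoate (one amine enantiomer, its stereocentre left unspecified in the SMILES) | CC([NH3+])c1ccccc1.[O-]C(=O)C[C@@](O)(C(C)C)c1ccc(OC)cc1
F8 | step 1 | (R)-3-hydroxy-3-(4-methoxyphenyl)-4-methylpentanoic acid | OC(=O)C[C@@](O)(C(C)C)c1ccc(OC)cc1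
F9 | step 1 | triethylsilyl (R)-3-(4-methoxyphenyl)-4-methyl-3-(triethylsilyloxy)pentanoate | CC(C)[C@](O[Si](CC)(CC)CC)(CC(=O)O[Si](CC)(CC)CC)c1ccc(OC)cc1
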